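**Retrosynthetic overview**
- Target 13 ⇐ trans-selective enolate benzylation of (R)-β-(3,4,5-trimethoxybenzyl)-γ-butyrolactone 10 with 3,4-dimethoxybenzyl bromide 11; this sets C3.
- Lactone 10 ⇐ catalytic enantioselective Baeyer–Villiger desymmetrisation of prochiral cyclobutanone 8; the ring C–O bond forms here and C4 is set.
- Cyclobutanone 8 ⇐ dichloroketene [2+2] with allylarene 4, then dechlorination; 4 ⇐ aryl Grignard plus allyl bromide.
- Ring order: the cyclobutanone is built first, then expanded to the lactone; both arenes are bought.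

Assumption: the sense of induction of the proposed catalyst cannot be predicted with certainty. The (S,S) form is written; its mirror image is used if a small test run (sign of rotation of 10) shows the opposite sense.

**Step 1**
Reactants: 1 5-bromo-1,2,3-trimethoxybenzene; 2 allyl bromide
Product: 4 5-allyl-1,2,3-trimethoxybenzene, via (3,4,5-trimethoxyphenyl)magnesium bromide 3 (not isolated)
Conditions: Mg turnings (1.2 equiv), I2 (crystal), THF, 50 °C, 2 h; then 2 (1.3 equiv), 0 °C to rt, 2 h
Reagents that add atoms: none
Why: Grignard formation followed by allylation of the arylmagnesium bromide with allyl bromide (direct and allylic displacement give the same product); no stereocenter is formed.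

**Step 2**
Reactants: 4 5-allyl-1,2,3-trimethoxybenzene; 5 trichloroacetyl chloride
Product: 8 3-(3,4,5-trimethoxybenzyl)cyclobutan-1-one, via dichloroketene 6 (not isolated), via 2,2-dichloro-3-(3,4,5-trimethoxybenzyl)cyclobutan-1-one 7 (not isolated)
Conditions: Zn dust (3 equiv), Et2O/DME (10:1), ultrasound, 15–25 °C, 5 (2 equiv) added over 2 h; then AcOH, Zn dust (6 equiv), rt to 40 °C, 12 h, same flask
Reagents that add atoms: none
Why: Thermal ketene–alkene [2+2] cycloaddition (carbonyl carbon bonds to the terminal CH2, so the benzyl group ends at C3) followed by Zn/AcOH reductive dechlorination; the product is achiral, with C3 a prochiral centre.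

**Step 3**
Reactants: 8 3-(3,4,5-trimethoxybenzyl)cyclobutan-1-one
Product: 10 (R)-4-(3,4,5-trimethoxybenzyl)dihydrofuran-2(3H)-one, via Criegee hydroperoxy hemiketal 9 (not isolated)
Conditions: (S,S)-imidodiphosphoric acid HN[P(=O)(O2C20H10Ar2)]2 (Ar = 2,4,6-triethylphenyl; each O2C20H10Ar2 an (S)-3,3′-diaryl-1,1′-binaphthalene-2,2′-diolate; 5 mol %), 35% aq. H2O2 (1.5 equiv), CHCl3, −40 °C, 24–48 h
Reagents that add atoms: hydrogen peroxide, OO
Why: Proposed new method: the confined chiral imidodiphosphoric acid should act bifunctionally, its P–OH activating the strained ketone for H2O2 addition to give Criegee adduct 9 and its P=O holding the hydroxyl of 9, so that inside the narrow chiral cleft only the conformer with the O–O bond antiperiplanar to one of the two enantiotopic ring CH2–C(OH) bonds is populated and that CH2 migrates to oxygen with loss of water, forming the ring C–O bond and fixing C4 as R (the cleft walls grip the flexible 3-benzyl group that open phosphoric acids read poorly); the closest known reaction types are the chiral phosphoric acid catalysed Baeyer–Villiger desymmetrisation of 3-arylcyclobutanones with aqueous H2O2 and the imidodiphosphoric acid catalysed sulfoxidation with aqueous H2O2.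

**Step 4**
Reactants: 10 (R)-4-(3,4,5-trimethoxybenzyl)dihydrofuran-2(3H)-one; 11 4-(bromomethyl)-1,2-dimethoxybenzene (3,4-dimethoxybenzyl bromide)
Product: 13 (3R,4R)-3-(3,4-dimethoxybenzyl)-4-(3,4,5-trimethoxybenzyl)dihydrofuran-2(3H)-one, via lithium lactone enolate 12 (not isolated)
Conditions: LiN(SiMe3)2 (1.05 equiv), THF, −78 °C, 1 h; then 11 (1.2 equiv), DMPU (2 equiv), −78 to −30 °C, 3 h
Reagents that add atoms: none
Why: Lithium enolate alkylation in which the benzyl bromide approaches the enolate face anti to the C4 benzyl group, giving the 3,4-trans lactone (3R) by 1,2-induction; trans is also the thermodynamic isomer, and C4 is not acidic, so it is not touched.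

**Compound list**
1 | 5-bromo-1,2,3-trimethoxybenzene | COc1cc(Br)cc(OC)c1OC | starting material
2 | allyl bromide (3-bromoprop-1-ene) | C=CCBr | starting material
3 | (3,4,5-trimethoxyphenyl)magnesium bromide | COc1cc([Mg]Br)cc(OC)c1OC | intermediate (not isolated)
4 | 5-allyl-1,2,3-trimethoxybenzene | C=CCc1cc(OC)c(OC)c(OC)c1 | intermediate
5 | trichloroacetyl chloride | ClC(=O)C(Cl)(Cl)Cl | starting material
6 | dichloroketene | O=C=C(Cl)Cl | intermediate (not isolated)
7 | 2,2-dichloro-3-(3,4,5-trimethoxybenzyl)cyclobutan-1-one (racemic) | COc1cc(CC2CC(=O)C2(Cl)Cl)cc(OC)c1OC | intermediate (not isolated)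
8 | 3-(3,4,5-trimethoxybenzyl)cyclobutan-1-one (achiral) | COc1cc(CC2CC(=O)C2)cc(OC)c1OC | intermediate
9 | 1-hydroperoxy-3-(3,4,5-trimethoxybenzyl)cyclobutan-1-ol (Criegee adduct, cis/trans not defined) | COc1cc(CC2CC(O)(OO)C2)cc(OC)c1OC | intermediate (not isolated)
10 | (R)-4-(3,4,5-trimethoxybenzyl)dihydrofuran-2(3H)-one | O=C1C[C@@H](Cc2cc(OC)c(OC)c(OC)c2)CO1 | intermediate
11 | 4-(bromomethyl)-1,2-dimethoxybenzene (3,4-dimethoxybenzyl bromide) | COc1ccc(CBr)cc1OC | starting material
12 | lithium (R)-4-(3,4,5-trimethoxybenzyl)-4,5-dihydrofuran-2-olate | [Li]OC1=C[C@@H](Cc2cc(OC)c(OC)c(OC)c2)CO1 | intermediate (not isolated)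
13 | (3R,4R)-3-(3,4-dimethoxybenzyl)-4-(3,4,5-trimethoxybenzyl)dihydrofuran-2(3H)-one (trans) | COc1ccc(C[C@H]2C(=O)OC[C@@H]2Cc2cc(OC)c(OC)c(OC)c2)cc1OC | target

**Step count and risks**
Total steps: 4. Longest linear sequence: 4 steps (1 → 4 → 8 → 10 → 13).

The three steps most likely to fail:

Step 3 (the proposed new oxidation). The catalyst class is untested for this oxidation, turnover in the cleft may be slow, and the flexible benzyl group may give an ee too low for a single-enantiomer product. The fallback uses known chemistry, sets out from 8 and comes back at 10. C2-symmetric lithium bis(1-phenylethyl)amide (whichever enantiomer a test run shows to give the R series), with Me3SiCl present in THF at −100 °C, removes one of the two enantiotopic α-protons of 8. This gives the silyl enol ether (R)-trimethyl{[3-(3,4,5-trimethoxybenzyl)cyclobut-1-en-1-yl]oxy}silane F1. Ozonolysis (O3, 1 equiv, CH2Cl2/MeOH, −78 °C) cleaves the enol ether double bond to (R)-4-oxo-3-(3,4,5-trimethoxybenzyl)butanoic acid F2. NaBH4 added to the same pot reduces the aldehyde to (R)-4-hydroxy-3-(3,4,5-trimethoxybenzyl)butanoic acid F3, and acidification with aqueous HCl closes F3 to 10.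

Step 2 (one-pot cycloaddition and dechlorination). Dichloroketene may oligomerise faster than it adds to the unactivated alkene, ZnCl2 may attack the electron-rich arene, and the second chlorine may come off slowly. The fallback sets out from 4 and comes back at 8, using a cationic two-carbon partner without halogen. N,N-Dimethylacetamide, (CF3SO2)2O and 2,4,6-collidine in 1,2-dichloroethane generate N,N-dimethylketeniminium triflate F4. At reflux F4 adds to the alkene of 4 to give N,N-dimethyl-3-(3,4,5-trimethoxybenzyl)cyclobutan-1-iminium triflate F5, and aqueous NaHCO3 hydrolyses F5 to 8.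

Step 4 (enolate benzylation). The electron-rich benzyl bromide is labile, and incomplete conversion or double alkylation can lower the yield. The fallback sets out from 10 and comes back at 13, replacing alkylation by aldol addition and hydrogenolysis. The enolate of 10 (LiN(SiMe3)2, THF, −78 °C) adds to 3,4-dimethoxybenzaldehyde anti to the C4 substituent. This gives (3S,4R)-3-[(3,4-dimethoxyphenyl)(hydroxy)methyl]-4-(3,4,5-trimethoxybenzyl)dihydrofuran-2(3H)-one F6 (trans on the ring, both carbinol epimers). Hydrogenolysis of the benzylic C–OH bond (H2, Pd/C, AcOH with a trace of HClO4, rt) gives 13 without touching the ring stereocenters.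

**Further compounds**
F1 | step 3 | (R)-trimethyl{[3-(3,4,5-trimethoxybenzyl)cyclobut-1-en-1-yl]oxy}silane | C[Si](C)(C)OC1=C[C@H](Cc2cc(OC)c(OC)c(OC)c2)C1
F2 | step 3 | (R)-4-oxo-3-(3,4,5-trimethoxybenzyl)butanoic acid | OC(=O)C[C@@H](Cc1cc(OC)c(OC)c(OC)c1)C=O
F3 | step 3 | (R)-4-hydroxy-3-(3,4,5-trimethoxybenzyl)butanoic acid | OC(=O)C[C@@H](Cc1cc(OC)c(OC)c(OC)c1)CO
F4 | step 2 | N,N-dimethylketeniminium triflate | C=C=[N+](C)C.[O-]S(=O)(=O)C(F)(F)F
F5 | step 2 | N,N-dimethyl-3-(3,4,5-trimethoxybenzyl)cyclobutan-1-iminium triflate | C[N+](C)=C1CC(Cc2cc(OC)c(OC)c(OC)c2)C1.[O-]S(=O)(=O)C(F)(F)F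
F6 | step 4 | (3S,4R)-3-[(3,4-dimethoxyphenyl)(hydroxy)methyl]-4-(3,4,5-trimethoxybenzyl)dihydrofuran-2(3H)-one (carbinol epimers) | COc1ccc(C(O)[C@H]2C(=O)OC[C@@H]2Cc2cc(OC)c(OC)c(OC)c2)cc1OC
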